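**Retrosynthetic overview** (cembrane numbering: C1 carries the acrylate C15(=C17H2)–C16O2Me; oxirane C3–C4; olefin C7=C8; ketone C11; carbinol C12)
1. The oxirane is formed last, by reagent-controlled epoxidation of the 3Z-olefin of the finished 14-membered ring (Z-olefin gives the cis-oxirane); a final zinc step unmasks C7=C8 and 12-OH.
2. The 14-membered ring comes from a cyclase-type C1–C2 closure: an ionised Z-allylic C2 acetate is captured by the distal C1=C15 bond of a 2-(silylmethyl)enoate, and silyl loss (in place of proton loss) leaves the exocyclic acrylate.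
3. Before ionisation, C7=C8 and 12-OH are tied together as an 8,12-bromoether (temporary oxane). The Z-allyl cation then cannot collapse to a six-membered ring, and the later epoxidation sees only one electron-rich olefin.
4. The acyclic C20 chain comes from a C9–C10 enolate alkylation of a chiral-pool methyl ketone (C10–C14 and C1; sets C12) with a Z,E-configured C10 allylic bromide (C2–C9); a Wittig reaction at C1 adds C15–C17.
5. Ring order: temporary oxane, then carbocycle, then oxirane.

Assumption: (S)-(+)-linalool (1, coriandrol) is bought in at least 95% ee; compounds carrying the temporary C7/C8 bromoether centres are handled as the pair of anti-adducts, and the C1 epimers are separated after step 10.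

**Step 1**
Reactants: 1 (S)-(+)-linalool [(3S)-3,7-dimethylocta-1,6-dien-3-ol]
Product: 3 (5S)-5-ethenyl-2-methoxy-5-methyloxolane, via lactol 2 (not isolated)
Conditions: O3, CH2Cl2–MeOH, −78 °C (Sudan Red 7B end point); Me2S, −78 → 20 °C; then p-TsOH·H2O (2 mol %), MeOH, 20 °C
Reagents that add atoms: methanol, CO
Why: Ozonolysis (Criegee mechanism, Me2S reduction) cleaves the electron-rich trisubstituted 6,7-olefin far faster than the vinyl group, the γ-hydroxy aldehyde closes to lactol 2, and acid-catalysed acetalisation in MeOH then locks the C12 oxygen and the C1 aldehyde in one methyl acetal, the S-configured C12 centre of the chiral pool being untouched.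

**Step 2**
Reactants: 3 (5S)-5-ethenyl-2-methoxy-5-methyloxolane
Product: 4 1-[(2S)-5-methoxy-2-methyloxolan-2-yl]ethan-1-one
Conditions: PdCl2 (10 mol %), CuCl (1 equiv, redox mediator), O2 (1 atm), DMF–H2O 7:1, 25 °C
Reagents that add atoms: water, O
Why: Tsuji–Wacker oxidation: Markovnikov hydroxypalladation of the only olefin left (a vinyl group on a fully substituted carbon, as in other 2-vinyl cyclic ethers) gives the methyl ketone C10–C11, and the quaternary C12 centre cannot epimerise.

**Step 3**
Reactants: 5 neryl acetate [(2Z)-3,7-dimethylocta-2,6-dien-1-yl acetate]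
Product: 6 (2Z,6E)-8-hydroxy-3,7-dimethylocta-2,6-dien-1-yl acetate
Conditions: SeO2 (0.3 equiv), t-BuOOH (3 equiv), salicylic acid (10 mol %), CH2Cl2, 20 °C
Reagents that add atoms: tert-butyl hydroperoxide, CC(C)(C)OO
Why: Riley oxidation with catalytic SeO2 (ene reaction then [2,3]-shift) attacks the more electron-rich terminal olefin and, as usual, its E-methyl group, which fixes the later 7E geometry while the 2Z-olefin, deactivated by the allylic acetate, is left alone.

**Step 4**
Reactants: 6 (2Z,6E)-8-hydroxy-3,7-dimethylocta-2,6-dien-1-yl acetate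
Product: 7 (2Z,6E)-8-bromo-3,7-dimethylocta-2,6-dien-1-yl acetate
Conditions: CBr4, PPh3, CH2Cl2, 0 °C
Reagents that add atoms: carbon tetrabromide, BrC(Br)(Br)Br
Why: Appel reaction: the primary allylic alcohol is displaced by bromide (SN2 on the alkoxyphosphonium ion) without allylic transposition or change of either olefin geometry.

**Step 5**
Reactants: 4 1-[(2S)-5-methoxy-2-methyloxolan-2-yl]ethan-1-one; 7 (2Z,6E)-8-bromo-3,7-dimethylocta-2,6-dien-1-yl acetate
Product: 9 (2Z,6E)-10-[(2S)-5-methoxy-2-methyloxolan-2-yl]-3,7-dimethyl-10-oxodeca-2,6-dien-1-yl acetate, via lithium enolate 8 (not isolated)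
Conditions: LiN(iPr)2 (LDA, 1.05 equiv), THF, −78 °C; then 7, −78 → −30 °C
Reagents that add atoms: none
Why: Kinetic enolate alkylation: 4 can enolise only towards its methyl group (C12 is quaternary) and the lithium enolate displaces the primary allylic bromide by SN2 at −78 °C much faster than it attacks the acetate, which forms C9–C10 and completes the C20 chain with the 3Z and 7E olefins in place.

**Step 6**
Reactants: 9 (2Z,6E)-10-[(2S)-5-methoxy-2-methyloxolan-2-yl]-3,7-dimethyl-10-oxodeca-2,6-dien-1-yl acetate
Product: 10 (2Z,6E)-10-[(2S)-5-hydroxy-2-methyloxolan-2-yl]-3,7-dimethyl-10-oxodeca-2,6-dien-1-yl acetate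
Conditions: AcOH–THF–H2O 3:1:1, 40 °C
Reagents that add atoms: water, O
Why: Acid-catalysed acetal hydrolysis converts the methyl furanoside into the lactol, i.e. the latent γ-hydroxy aldehyde, under conditions that leave the allylic acetate and both trisubstituted olefins intact.

**Step 7**
Reactants: 10 (2Z,6E)-10-[(2S)-5-hydroxy-2-methyloxolan-2-yl]-3,7-dimethyl-10-oxodeca-2,6-dien-1-yl acetate
Product: 11 (2Z)-6-bromo-6-[(6S)-2,6-dimethyl-5-oxo-6-(3-oxopropyl)oxan-2-yl]-3-methylhex-2-en-1-yl acetate
Conditions: NBS (1.05 equiv), NaHCO3, CH2Cl2, 0 °C, dark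
Reagents that add atoms: N-bromosuccinimide, O=C1CCC(=O)N1Br
Why: Bromoetherification: the bromonium ion forms reversibly on the most nucleophilic olefin (7,8; the 3,4-olefin is deactivated by the allylic acetate) and is trapped 6-exo at the tertiary C8 by the C12 oxygen of the open hydroxy aldehyde form (anti addition), so that one oxane masks both the 12-OH and the 7,8-olefin and frees the C1 aldehyde, the two new centres C7/C8 being temporary and erased in step 12.

**Step 8**
Reactants: 12 methyl (triphenyl-λ5-phosphanylidene)acetate; 13 (iodomethyl)trimethylsilane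
Product: 15 methyl 2-(triphenyl-λ5-phosphanylidene)-3-(trimethylsilyl)propanoate, via phosphonium iodide 14 (not isolated)
Conditions: 12 (2 equiv), 13 (1 equiv), EtOAc, reflux; filter off the phosphonium salt
Reagents that add atoms: none
Why: C-Alkylation of the stabilised ylide by the primary iodide gives phosphonium salt 14, which a second equivalent of 12 deprotonates (transylidation), the standard way to α-substituted stabilised Wittig reagents.

**Step 9**
Reactants: 11 (2Z)-6-bromo-6-[(6S)-2,6-dimethyl-5-oxo-6-(3-oxopropyl)oxan-2-yl]-3-methylhex-2-en-1-yl acetate; 15 methyl 2-(triphenyl-λ5-phosphanylidene)-3-(trimethylsilyl)propanoate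
Product: 16 methyl (2Z)-5-[(2S)-6-[(4Z)-6-acetoxy-1-bromo-4-methylhex-4-en-1-yl]-2,6-dimethyl-3-oxooxan-2-yl]-2-[(trimethylsilyl)methyl]pent-2-enoate
Conditions: 15 (1.5 equiv), toluene, 80 °C
Reagents that add atoms: none
Why: Wittig olefination: the stabilised ylide reacts with the aldehyde only (the hindered ketone and the secondary bromide are inert) and installs C15 with both the C16 ester and the C17 allylsilane, the E/Z ratio of this olefin being irrelevant because it is consumed in the next step.

**Step 10**
Reactants: 16 methyl (2Z)-5-[(2S)-6-[(4Z)-6-acetoxy-1-bromo-4-methylhex-4-en-1-yl]-2,6-dimethyl-3-oxooxan-2-yl]-2-[(trimethylsilyl)methyl]pent-2-enoate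
Product: 18 methyl 2-[(1S,3Z,12S)-7-bromo-8,12-epoxy-4,8,12-trimethyl-11-oxocyclotetradec-3-en-1-yl]prop-2-enoate, via allyl cation 17 (not isolated)
Conditions: Me3SiOSO2CF3 (TMSOTf, 0.3 equiv), 2,6-di-tert-butyl-4-methylpyridine (0.5 equiv), CH2Cl2, slow addition of 16 to 1 mM, −78 → −40 °C
Reagents that add atoms: none
Why: Proposed new method: TMSOTf ionises the 3,3-disubstituted allylic acetate (Me3SiOAc leaves) to the Z-configured allyl cation 17, which, because the 7,8-olefin is masked and the usual neryl-to-terpinyl six-ring collapse is therefore impossible, is captured at its primary terminus C2 by the tethered allylsilane in an SE2′ reaction (β-silyl cation, loss of Me3Si+ regenerates TMSOTf), forming C1–C2, the 14-membered carbocycle and the exocyclic C15=C17 acrylate in the way a cembrene synthase closes its ring with proton loss; the closest known reactions are Lewis-acid-mediated couplings of allyl cations from allylic halides or acetates with allylsilanes and allylstannanes and the BF3-promoted allylstannane macrocyclisations to 14-membered cembranoids; the low temperature is meant to hold the 3Z geometry, and C1 is formed as an epimer pair with no reliable bias from the remote 12S centre, from which the 1S isomer is separated by chromatography.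

**Step 11**
Reactants: 18 methyl 2-[(1S,3Z,12S)-7-bromo-8,12-epoxy-4,8,12-trimethyl-11-oxocyclotetradec-3-en-1-yl]prop-2-enoate
Product: 19 methyl 2-[(1S,3R,4S,12S)-7-bromo-3,4:8,12-diepoxy-4,8,12-trimethyl-11-oxocyclotetradecyl]prop-2-enoate
Conditions: Shi ketone (D-fructose-derived, 0.3 equiv), Oxone (2KHSO5·KHSO4·K2SO4), K2CO3, Bu4NHSO4, MeCN–CH2(OMe)2–aq. Na2B4O7 buffer, 0 °C
Reagents that add atoms: potassium peroxymonosulfate (KHSO5), [K+].[O-]S(=O)(=O)OO
Why: Shi asymmetric epoxidation: the dioxirane of the D-fructose-derived ketone adds syn to the only electron-rich olefin left (the acrylate is electron-poor, the 7,8-olefin is masked) through the spiro transition state that gives R configuration at the olefinic CH carbon C3, so the 3Z geometry translates into the (3R,4S)-cis-oxirane.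

**Step 12**
Reactants: 19 methyl 2-[(1S,3R,4S,12S)-7-bromo-3,4:8,12-diepoxy-4,8,12-trimethyl-11-oxocyclotetradecyl]prop-2-enoate
Product: 20 methyl 2-[(1S,3R,4S,7E,12S)-3,4-epoxy-12-hydroxy-4,8,12-trimethyl-11-oxocyclotetradec-7-en-1-yl]prop-2-enoate
Conditions: Zn dust (activated), NH4Cl, EtOH, 60 °C
Reagents that add atoms: none
Why: Boord-type reductive β-elimination: zinc inserts into the C7–Br bond and the anti-periplanar C8–O bond is expelled, which returns the 7E-olefin from either anti-adduct (anti elimination reverses the anti addition of step 7) and the free 12-OH under near-neutral conditions that the oxirane, ketone and acrylate should tolerate.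

**Compound list**
1 | (S)-(+)-linalool, (3S)-3,7-dimethylocta-1,6-dien-3-ol | C=C[C@@](C)(O)CCC=C(C)C | starting material
2 | (5S)-5-ethenyl-5-methyloxolan-2-ol (lactol, anomer mixture) | OC1CC[C@](C)(O1)C=C | intermediate (not isolated)
3 | (5S)-5-ethenyl-2-methoxy-5-methyloxolane (anomer mixture) | COC1CC[C@](C)(O1)C=C | intermediate
4 | 1-[(2S)-5-methoxy-2-methyloxolan-2-yl]ethan-1-one (anomer mixture) | COC1CC[C@](C)(O1)C(C)=O | intermediate
5 | neryl acetate, (2Z)-3,7-dimethylocta-2,6-dien-1-yl acetate | CC(C)=CCC/C(C)=C\COC(C)=O | starting material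
6 | (2Z,6E)-8-hydroxy-3,7-dimethylocta-2,6-dien-1-yl acetate | OC/C(C)=C/CC/C(C)=C\COC(C)=O | intermediate
7 | (2Z,6E)-8-bromo-3,7-dimethylocta-2,6-dien-1-yl acetate | BrC/C(C)=C/CC/C(C)=C\COC(C)=O | intermediate
8 | lithium 1-[(2S)-5-methoxy-2-methyloxolan-2-yl]ethen-1-olate (lithium enolate of 4) | COC1CC[C@](C)(O1)C(=C)O[Li] | intermediate (not isolated)
9 | (2Z,6E)-10-[(2S)-5-methoxy-2-methyloxolan-2-yl]-3,7-dimethyl-10-oxodeca-2,6-dien-1-yl acetate | COC1CC[C@](C)(O1)C(=O)CC/C(C)=C/CC/C(C)=C\COC(C)=O | intermediate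
10 | (2Z,6E)-10-[(2S)-5-hydroxy-2-methyloxolan-2-yl]-3,7-dimethyl-10-oxodeca-2,6-dien-1-yl acetate (lactol) | OC1CC[C@](C)(O1)C(=O)CC/C(C)=C/CC/C(C)=C\COC(C)=O | intermediate
11 | (2Z)-6-bromo-6-[(6S)-2,6-dimethyl-5-oxo-6-(3-oxopropyl)oxan-2-yl]-3-methylhex-2-en-1-yl acetate (C7/C8 of the cembrane skeleton: both anti-adducts) | O=CCC[C@](C)(O1)C(=O)CCC1(C)C(Br)CC/C(C)=C\COC(C)=O | intermediate
12 | methyl (triphenyl-λ5-phosphanylidene)acetate | COC(=O)C=P(c1ccccc1)(c1ccccc1)c1ccccc1 | starting material
13 | (iodomethyl)trimethylsilane | C[Si](C)(C)CI | starting material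
14 | [1-methoxy-1-oxo-3-(trimethylsilyl)propan-2-yl]triphenylphosphonium iodide | COC(=O)C(C[Si](C)(C)C)[P+](c1ccccc1)(c1ccccc1)c1ccccc1.[I-] | intermediate (not isolated)
15 | methyl 2-(triphenyl-λ5-phosphanylidene)-3-(trimethylsilyl)propanoate | COC(=O)C(C[Si](C)(C)C)=P(c1ccccc1)(c1ccccc1)c1ccccc1 | intermediate
16 | methyl (2Z)-5-[(2S)-6-[(4Z)-6-acetoxy-1-bromo-4-methylhex-4-en-1-yl]-2,6-dimethyl-3-oxooxan-2-yl]-2-[(trimethylsilyl)methyl]pent-2-enoate (both C7/C8 anti-adducts) | COC(=O)/C(C[Si](C)(C)C)=C/CC[C@](C)(O1)C(=O)CCC1(C)C(Br)CC/C(C)=C\COC(C)=O | intermediate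
17 | Z-allyl cation from 16 (C2–C3–C4 cation, triflate counter-ion) | COC(=O)/C(C[Si](C)(C)C)=C/CC[C@](C)(O1)C(=O)CCC1(C)C(Br)CC/C(C)=C\[CH2+].[O-]S(=O)(=O)C(F)(F)F | intermediate (not isolated)
18 | methyl 2-[(1S,3Z,12S)-7-bromo-8,12-epoxy-4,8,12-trimethyl-11-oxocyclotetradec-3-en-1-yl]prop-2-enoate (both C7/C8 anti-adducts) | C=C(C(=O)OC)[C@H]1CC[C@](C)(O2)C(=O)CCC2(C)C(Br)CC/C(C)=C\C1 | intermediate
19 | methyl 2-[(1S,3R,4S,12S)-7-bromo-3,4:8,12-diepoxy-4,8,12-trimethyl-11-oxocyclotetradecyl]prop-2-enoate (both C7/C8 anti-adducts) | C=C(C(=O)OC)[C@H]1CC[C@](C)(O2)C(=O)CCC2(C)C(Br)CC[C@]3(C)O[C@@H]3C1 | intermediate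
20 | methyl 2-[(1S,3R,4S,7E,12S)-3,4-epoxy-12-hydroxy-4,8,12-trimethyl-11-oxocyclotetradec-7-en-1-yl]prop-2-enoate | C=C(C(=O)OC)[C@H]1CC[C@](C)(O)C(=O)CC/C(C)=C/CC[C@]2(C)O[C@@H]2C1 | target

**Step count and risks**
Total: 12 steps. Longest linear sequence: 9 steps (1, 2, 5, 6, 7, 9, 10, 11, 12).

Most likely to fail, in this order:

Step 10. The allyl cation may eliminate to a triene, lose the 3Z geometry through reversible ion-pair return at C4, or give an unfavourable C1 epimer ratio. Fallback: close the ring under neutral conditions through a π-allylpalladium complex instead of a free cation. Setting out from 11, the aldehyde is olefinated (toluene, 80 °C) with methyl 3-(tributylstannyl)-2-(triphenyl-λ5-phosphanylidene)propanoate F1, made from 12 and (iodomethyl)tributylstannane in the same way as 15. This gives the allylstannane seco-acetate methyl (2Z)-5-[(2S)-6-[(4Z)-6-acetoxy-1-bromo-4-methylhex-4-en-1-yl]-2,6-dimethyl-3-oxooxan-2-yl]-2-[(tributylstannyl)methyl]pent-2-enoate F2. F2 is cyclised with Pd(PPh3)4 (10 mol %) and LiCl in THF at 50 °C under high dilution: zerovalent palladium ionises the allylic acetate to the anti-π-allyl complex, and the allylstannane couples at C2 with allyl transposition. The fallback comes back to the route at 18.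

Step 12. Warm zinc and the zinc halide formed may open the trisubstituted oxirane, and part of the olefin may come back as 7Z. Fallback: close the oxirane only after the unmasking. Setting out from 18, trichloroisocyanuric acid in acetone–H2O at 0 °C gives the chlorohydrin methyl 2-[(1S,3S,4S,12S)-7-bromo-3-chloro-8,12-epoxy-4-hydroxy-4,8,12-trimethyl-11-oxocyclotetradecyl]prop-2-enoate F4 (anti addition, water at the tertiary C4). Zn and AcOH in THF at 25 °C then open the bromoether; an alkyl chloride is inert to zinc and no oxirane is present. This gives methyl 2-[(1S,3S,4S,7E,12S)-3-chloro-4,12-dihydroxy-4,8,12-trimethyl-11-oxocyclotetradec-7-en-1-yl]prop-2-enoate F5. K2CO3 in acetone closes the oxirane with inversion at C3, and the fallback comes back to the route at 20.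

Step 11. The reagent-controlled face may be mismatched with the intrinsic facial bias of the oxane-bridged macrocycle, giving the wrong oxirane face or low conversion. Fallback: deliver the oxygen by anti addition and inversion, which places it on the face opposite to the one an electrophilic oxidant attacks. Setting out from 18, NBS in THF–H2O at 0 °C gives the bromohydrin methyl 2-[(1S,3S,4S,12S)-3,7-dibromo-8,12-epoxy-4-hydroxy-4,8,12-trimethyl-11-oxocyclotetradecyl]prop-2-enoate F3 (Br at C3, OH at the tertiary C4). K2CO3 in acetone closes it with inversion at C3, and the fallback comes back to the route at 19.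

**Further compounds**
F1 | step 10 | methyl 3-(tributylstannyl)-2-(triphenyl-λ5-phosphanylidene)propanoate | COC(=O)C(C[Sn](CCCC)(CCCC)CCCC)=P(c1ccccc1)(c1ccccc1)c1ccccc1
F2 | step 10 | methyl (2Z)-5-[(2S)-6-[(4Z)-6-acetoxy-1-bromo-4-methylhex-4-en-1-yl]-2,6-dimethyl-3-oxooxan-2-yl]-2-[(tributylstannyl)methyl]pent-2-enoate | COC(=O)/C(C[Sn](CCCC)(CCCC)CCCC)=C/CC[C@](C)(O1)C(=O)CCC1(C)C(Br)CC/C(C)=C\COC(C)=O
F3 | step 11 | methyl 2-[(1S,3S,4S,12S)-3,7-dibromo-8,12-epoxy-4-hydroxy-4,8,12-trimethyl-11-oxocyclotetradecyl]prop-2-enoate | C=C(C(=O)OC)[C@H]1CC[C@](C)(O2)C(=O)CCC2(C)C(Br)CC[C@](C)(O)[C@@H](Br)C1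
F4 | step 12 | methyl 2-[(1S,3S,4S,12S)-7-bromo-3-chloro-8,12-epoxy-4-hydroxy-4,8,12-trimethyl-11-oxocyclotetradecyl]prop-2-enoate | C=C(C(=O)OC)[C@H]1CC[C@](C)(O2)C(=O)CCC2(C)C(Br)CC[C@](C)(O)[C@@H](Cl)C1
F5 | step 12 | methyl 2-[(1S,3S,4S,7E,12S)-3-chloro-4,12-dihydroxy-4,8,12-trimethyl-11-oxocyclotetradec-7-en-1-yl]prop-2-enoate | C=C(C(=O)OC)[C@H]1CC[C@](C)(O)C(=O)CC/C(C)=C/CC[C@](C)(O)[C@@H](Cl)C1
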